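**Abbreviations and numbering.** TIPS = triisopropylsilyl, Tf = trifluoromethanesulfonyl, DIC = N,N'-diisopropylcarbodiimide, dme = 1,2-dimethoxyethane. Dihydrobenzofuran atoms are O1, C2, C3, C3a, C4–C7, C7a, with primes for ring 2. Flavanone numbering (O1, C2, C3, C4, C4a, C5–C8, C8a) is used for compounds 1–5.

**Remark on the chemistry (assumption).** (S)-Naringenin is taken as enantiopure material; its optical purity would be checked by chiral HPLC before use, because samples of natural origin can be partly racemic.

## Analysis of the target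

The target 23 is a resveratrol trimer built from two 2,3-dihydro-1-benzofurans, ring 1 and ring 2, joined by the single bond C3–C6'. Ring 1 carries an (E)-4-hydroxystyryl group at C6, ring 2 a 3,5-dihydroxyphenyl group at C3', and each ring has a 4-hydroxyphenyl group on C2/C2' and a hydroxyl on C4/C4'. The four stereocentres C2, C3, C2' and C3' are all S, the two aryl groups are trans in each ring, and the two rings are the same stereochemical unit used twice. The sensitive groups are seven free phenols (oxidised as phenoxides), an E-stilbene (light, acid-induced cyclisation) and the two benzylic aryl ether bonds O1–C2 and O1'–C2'. These two bonds lie para to a phenol oxygen and are opened by acids, Lewis acids and hydrogenolysis, which rules out boron-halide demethylation or hydrogenolytic debenzylation at the end. The hard parts are the C3–C6' bond, which joins a doubly benzylic stereocentre flanked by the C2 aryl group and the C4 oxygen to an arene, the absolute control of four centres, and a mild end game. The plan rests on one feature of each ring: O1, the (S)-configured O–CH(4-hydroxyphenyl) carbon C2 and the benzo ring C3a–C7a, with oxygen at C4 and a substituent at C6, are (S)-naringenin 1 without its carbonyl carbon. Flavanone C4a becomes C3a, the chelated 5-hydroxyl becomes the C4 hydroxyl and the 7-oxygen sits where the C6 substituent goes, so the carbonyl carbon only has to be moved out of the ring.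

## Retrosynthetic reasoning

**Protecting groups (23 ⇐ 22).** All seven phenols are carried as triisopropylsilyl ethers, so the last step is a buffered fluoride desilylation. This is the one global deprotection that touches neither the O1–C2 and O1'–C2' ethers nor the stilbene. Methyl ethers would be easier to carry, but their removal would need boron halides, which open exactly these benzylic ethers. This choice fixes the silylated building blocks 12 and 19.

**C3–C6' bond (22 ⇐ 21 + 16).** The bond between the stereogenic C3 of ring 1 and the aryl carbon C6' of ring 2 is cut because it is the only link between the two dihydrobenzofurans and leaves two pieces with the same substitution pattern. The forward reaction is a decarboxylative arylation. The redox-active ester 21 must give a planar benzylic C3 radical, and the catalyst must deliver the aryl group of boronic acid 16 anti to the C2 aryl group. The gain is convergence, and a C3 centre set by the neighbouring C2 centre.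

**Styryl group (21 ⇐ 20 ⇐ 9 + 19).** The C6–vinyl bond is cut to the aryl triflate 9 and styrene 19 (from 17). The Heck reaction is placed before the radical step so that no aryl triflate is present when nickel and a boronic acid meet.

**Ring-2 unit (16 ⇐ 15 ⇐ 10 + 14).** The C6'–boron bond comes from the triflate of 15. The C3'–aryl bond is cut by the same decarboxylative logic, here with arylzinc 14 (from 12, from 11) and redox-active ester 10 (from 9). The forward reaction must again place the incoming aryl group trans to the C2' aryl group.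

**Common intermediate (9 ⇐ 8 ⇐ 7).** Both halves are taken from one acid, 9, so every step up to it serves the target twice. Its C3 carboxyl group is the handle for both radical steps, and its C3 configuration is irrelevant.

**Key disconnection (7 ⇐ 5).** The C3–C3a bond of the dihydrofuran is cut and the ester carbon is reinserted between C3 and C3a, which restores a six-membered 3-diazochroman-4-one, 5. In the forward direction, loss of the diazo nitrogen must be accompanied by a shift of the aryl carbon from the carbonyl carbon to C3, and the solvent alcohol must trap the ketene. The gain is that O1–C2 and the C2 configuration arrive ready-made, no trans-selective cyclisation is needed, and the carbon expelled from the ring becomes the carboxyl handle.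

**Precursor (5 ⇐ 3 ⇐ 2 ⇐ 1).** The diazo group is placed at C3, the only enolisable position. The 4'-hydroxyl is silylated and the 7-hydroxyl, the most acidic phenol of 1, is turned into the triflate that later becomes either the styryl group or the boronic acid. These three steps must not let a C3 carbanion open the pyranone, since that would racemise C2.

## Alternatives that were turned down

**Alternative 1:** Ring 1 is cut at C2–aryl and C3–C6' across an alkene, and O1–C2 is closed later. In the key step an aryllithium adds to the boron of a β-aryl alkenyl boronate, and a palladium catalyst with a chiral ferrocenyl bisphosphine joins the ate complex to an aryl bromide that already contains ring 2. The aryl group on boron shifts to C2 and gives the anti boronate A1.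
- For: two C–C bonds and two stereocentres form in one catalytic step, and C3 is set by the catalyst. On this point it is stronger than the chosen route, which relies on the neighbouring C2 centre and on photochemistry.
- Against: the alkene carbon C3 bears a 2,6-dioxygenated aryl group, far more hindered than the simple vinyl boronates on which this coupling works well. The bromide released tends to inhibit the metallate shift. Ring 2 must first be made enantiopure by some other method. The C2–boron bond of A1 must then be exchanged for C2–O1 with inversion at a 4-methoxybenzylic carbon that ionises easily. The silyloxymethyl group needs three further steps to become the styryl group, and the methyl ethers call for a boron-halide end game.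
- In its place the chosen route takes both C2 centres from one natural product, uses one intermediate for both rings and ends with fluoride.

**Alternative 2:** The benzo ring of ring 2 is cut at C3a'–C4' and C7'–C7a' into a cyclobutenone that carries ring 1 and a siloxyalkyne that carries the C3'–C2' chain. Heating opens the cyclobutenone to a vinylketene, which adds to the alkyne, reopens and closes in a six-electron step to the phenol A2.
- For: the regiochemistry of the new arene is fixed by the mechanism, and the hindered C3–aryl bond exists before the arene does, so no coupling at a stereocentre is needed. This is a real advantage over the chosen radical coupling.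
- Against: both components are chiral and take many steps. One of them already contains the complete trans ring 1 with its C3 substituent, so C3 and C3' each need an asymmetric method of their own. The cascade needs prolonged heating of acid-labile benzylic ethers. A2 still has to be closed to ring 2 by ionisation at C2'. The hallmark of the benzannulation, a free C4' hydroxyl next to a silylated C7a' oxygen, gains nothing here, because the two oxygens flank C3a' symmetrically and closure on either gives the same ring. Methyl ethers again decide the end game.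
- The chosen route is much shorter and sets the two remaining centres by substrate control.

**Alternative 3:** Both O1–C2 and O1'–C2' are cut. C3 and C3' are fixed beforehand by reduction of two α-aryl ketones under dynamic kinetic resolution. Acid in an alcohol then removes four methoxymethyl groups, ionises both 4-methoxybenzylic carbinols and lets the phenols close both rings trans, giving A3 whatever the carbinol configuration.
- For: it uses the very cation stability that is a liability elsewhere, closes two rings in one flask and uses only well-known reaction types. It is the more conservative plan and in that respect stronger than a photochemical contraction without direct precedent.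
- Against: C2 and C2' are only as pure as the trans preference of cation capture allows. The cation next to the diaryl methine C3–H can eliminate or suffer aryl and hydride shifts, which erases C3. Two remote ketones must each be reduced with high catalyst control. A3 still carries a methyl ester, which needs three steps to become the styryl group, and four methyl ethers, whose removal threatens the O1–C2 bonds.
- The chosen route buys C2 and C2' instead of deriving them, and keeps acids out of the end game.

Key step: step 4

## Route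

**Step 1**
Reactants: 1 (S)-naringenin, (2S)-5,7-dihydroxy-2-(4-hydroxyphenyl)chroman-4-one
Product: 2 (2S)-5-hydroxy-2-(4-hydroxyphenyl)-4-oxochroman-7-yl trifluoromethanesulfonate
Conditions: PhNTf2 (1.05 equiv), i-Pr2NEt (1.2 equiv), THF, 0 °C to rt
Reagents that add atoms: N-phenylbis(trifluoromethanesulfonimide), O=S(=O)(N(c1ccccc1)S(=O)(=O)C(F)(F)F)C(F)(F)F
Why: Chemoselective phenol triflation: the 7-hydroxyl, para to the carbonyl, is the most acidic phenol and the only one the amine ionises, the 5-hydroxyl is locked in a hydrogen bond and the 4'-hydroxyl is an ordinary phenol. The 7-phenoxide is a vinylogous carboxylate, so C3 is not deprotonated and C2 is not at risk.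

**Step 2**
Reactants: 2 (2S)-5-hydroxy-2-(4-hydroxyphenyl)-4-oxochroman-7-yl trifluoromethanesulfonate
Product: 3 (2S)-5-hydroxy-4-oxo-2-[4-(triisopropylsilyloxy)phenyl]chroman-7-yl trifluoromethanesulfonate
Conditions: TIPSCl (1.2 equiv), imidazole (2.5 equiv), CH2Cl2/DMF, 0 °C to rt
Reagents that add atoms: chlorotriisopropylsilane, CC(C)[Si](Cl)(C(C)C)C(C)C
Why: Silylation of the only unchelated phenol; the hydrogen-bonded 5-hydroxyl does not react, and imidazole is too weak a base to enolise the flavanone at a useful rate.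

**Step 3**
Reactants: 3 (2S)-5-hydroxy-4-oxo-2-[4-(triisopropylsilyloxy)phenyl]chroman-7-yl trifluoromethanesulfonate
Product: 5 (2R)-3-diazo-5-hydroxy-4-oxo-2-[4-(triisopropylsilyloxy)phenyl]chroman-7-yl trifluoromethanesulfonate, via 3-trifluoroacetyl ketone 4 (not isolated)
Conditions: LiN(SiMe3)2 (2.2 equiv), THF, −78 °C; CF3CO2CH2CF3, −78 °C; cold aq. HCl; then MsN3, Et3N, H2O (1 equiv), MeCN, 0 °C to rt
Reagents that add atoms: mesyl azide, CS(=O)(=O)N=[N+]=[N-] (the two diazo nitrogens); 2,2,2-trifluoroethyl trifluoroacetate, O=C(OCC(F)(F)F)C(F)(F)F (trifluoroacetyl group of 4 only)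
Why: Detrifluoroacetylative diazo transfer: the phenoxide/enolate dianion is C-acylated at C3, the only enolisable position, and the acidic 1,3-dicarbonyl compound 4 takes the diazo group from the sulfonyl azide while the trifluoroacetyl group leaves on the sulfonamide. The enolate is kept at −78 °C and short-lived because a C3 carbanion can expel the ring-A phenoxide and so racemise C2. The descriptor of C2 changes to R only because the diazo carbon now outranks the aryl group; the spatial arrangement is that of 1.

**Step 4**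
Reactants: 5 (2R)-3-diazo-5-hydroxy-4-oxo-2-[4-(triisopropylsilyloxy)phenyl]chroman-7-yl trifluoromethanesulfonate
Product: 7 methyl (2S)-4-hydroxy-2-[4-(triisopropylsilyloxy)phenyl]-6-(trifluoromethylsulfonyloxy)-2,3-dihydro-1-benzofuran-3-carboxylate (both C3 epimers), via ketene 6 (not isolated)
Conditions: hν (365 nm), degassed MeOH/THF, 5 °C
Reagents that add atoms: methanol, CO
Why: Proposed new method: excitation of the α-diazoketone, which the ring holds in the s-Z geometry, expels N2 while the anti-periplanar C4–C4a bond of the flavanone (C4a becomes C3a) shifts to the diazo carbon, in concert or through a short-lived singlet acylcarbene, and the ketene 6 is trapped by methanol as the ester. The closest known reaction type is the photochemical Wolff ring contraction of cyclic 2-diazo ketones, benzo-fused ones included; it has not been shown on a 2-aryl-3-diazochroman-4-one with a stereogenic C2–H. The dihydrofuran ring (O1, C2, C3, C3a, C7a) arises by contraction of the pyranone through a 1,2-shift, so it is not a cyclisation and no Baldwin mode applies; the O1–C2 and O1–C7a bonds are never broken. No stereocentre is made under control: C2 is a spectator and keeps the arrangement of 1, and C3 forms as both epimers by unselective protonation of the ester enol, which does not matter because C3 later becomes a planar radical. The selectivity needed is aryl migration over a 1,2-hydride shift from C2 (which would give the flavone and erase C2) and over insertion of a free carbene into the O–H bond of the solvent. The locked s-Z geometry, the electron-rich migrating carbon flanked by two oxygens and direct irradiation at a wavelength the product does not absorb favour the concerted path. Excited-state proton transfer in the chelated 5-hydroxy ketone only returns ground-state 5, so it can cost quantum efficiency but not material.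

**Step 5**
Reactants: 7 methyl (2S)-4-hydroxy-2-[4-(triisopropylsilyloxy)phenyl]-6-(trifluoromethylsulfonyloxy)-2,3-dihydro-1-benzofuran-3-carboxylate
Product: 8 methyl (2S)-4-(triisopropylsilyloxy)-2-[4-(triisopropylsilyloxy)phenyl]-6-(trifluoromethylsulfonyloxy)-2,3-dihydro-1-benzofuran-3-carboxylate (C3 epimers)
Conditions: TIPSOTf (1.3 equiv), 2,6-lutidine (2.5 equiv), CH2Cl2, 0 °C to rt
Reagents that add atoms: triisopropylsilyl trifluoromethanesulfonate, CC(C)[Si](OS(=O)(=O)C(F)(F)F)(C(C)C)C(C)C
Why: Silylation of the hindered C4 phenol with a silyl triflate and a non-nucleophilic base removes the last acidic proton before the organometallic steps.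

**Step 6**
Reactants: 8 methyl (2S)-4-(triisopropylsilyloxy)-2-[4-(triisopropylsilyloxy)phenyl]-6-(trifluoromethylsulfonyloxy)-2,3-dihydro-1-benzofuran-3-carboxylate
Product: 9 (2S)-4-(triisopropylsilyloxy)-2-[4-(triisopropylsilyloxy)phenyl]-6-(trifluoromethylsulfonyloxy)-2,3-dihydro-1-benzofuran-3-carboxylic acid (C3 epimers)
Conditions: Me3SnOH (6 equiv), ClCH2CH2Cl, 80 °C; dilute aq. HCl wash
Reagents that add atoms: trimethyltin hydroxide, C[Sn](C)(C)O (the hydroxyl oxygen)
Why: Tin-hydroxide ester hydrolysis under near-neutral conditions, chosen because aqueous hydroxide would attack the aryl silyl ethers and the aryl triflate. A five-membered-ring enolate at C3 cannot easily expel O1 (the reverse of a 5-endo closure), so C2 should be safe.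

**Step 7**
Reactants: 9 (2S)-4-(triisopropylsilyloxy)-2-[4-(triisopropylsilyloxy)phenyl]-6-(trifluoromethylsulfonyloxy)-2,3-dihydro-1-benzofuran-3-carboxylic acid
Product: 10 1,3-dioxoisoindolin-2-yl (2S)-4-(triisopropylsilyloxy)-2-[4-(triisopropylsilyloxy)phenyl]-6-(trifluoromethylsulfonyloxy)-2,3-dihydro-1-benzofuran-3-carboxylate (C3 epimers)
Conditions: N-hydroxyphthalimide, DIC, DMAP (10 mol%), CH2Cl2, rt
Reagents that add atoms: N-hydroxyphthalimide, ON1C(=O)c2ccccc2C1=O
Why: Steglich-type esterification gives the redox-active N-acyloxyphthalimide needed for single-electron decarboxylation.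

**Step 8**
Reactants: 11 5-bromobenzene-1,3-diol
Product: 12 1-bromo-3,5-bis(triisopropylsilyloxy)benzene
Conditions: TIPSCl (2.4 equiv), imidazole (5 equiv), DMF, rt
Reagents that add atoms: chlorotriisopropylsilane, CC(C)[Si](Cl)(C(C)C)C(C)C
Why: Routine double silylation of a resorcinol; it gives the 3,5-dioxygenated aryl unit in the same protecting group as the rest.

**Step 9**
Reactants: 12 1-bromo-3,5-bis(triisopropylsilyloxy)benzene; 10 1,3-dioxoisoindolin-2-yl (2S)-4-(triisopropylsilyloxy)-2-[4-(triisopropylsilyloxy)phenyl]-6-(trifluoromethylsulfonyloxy)-2,3-dihydro-1-benzofuran-3-carboxylate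
Product: 15 (2S,3S)-3-[3,5-bis(triisopropylsilyloxy)phenyl]-4-(triisopropylsilyloxy)-2-[4-(triisopropylsilyloxy)phenyl]-2,3-dihydro-1-benzofuran-6-yl trifluoromethanesulfonate, via aryllithium 13 (not isolated), via arylzinc chloride 14 (not isolated)
Conditions: 12, n-BuLi, THF, −78 °C; ZnCl2, −78 °C to rt; then 10, NiCl2·dme (20 mol%), 4,4'-di-tert-butyl-2,2'-bipyridine (40 mol%), THF/DMF, rt
Reagents that add atoms: n-butyllithium, [Li]CCCC, and zinc chloride, Cl[Zn]Cl (their metal and chlorine atoms appear only in 13 and 14; 15 holds atoms of 10 and 12 alone)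
Why: Nickel-catalysed decarboxylative Negishi-type arylation of a secondary redox-active ester: single-electron reduction of 10 releases CO2 and a planar benzylic radical at C3 (C3' of the target), which the arylnickel species captures on the face away from the C2 aryl group, so that reductive elimination sets C3 as S, trans to C2. Bipyridine-ligated nickel inserts only slowly into aryl triflates, so the triflate should survive.

**Step 10**
Reactants: 15 (2S,3S)-3-[3,5-bis(triisopropylsilyloxy)phenyl]-4-(triisopropylsilyloxy)-2-[4-(triisopropylsilyloxy)phenyl]-2,3-dihydro-1-benzofuran-6-yl trifluoromethanesulfonate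
Product: 16 [(2S,3S)-3-[3,5-bis(triisopropylsilyloxy)phenyl]-4-(triisopropylsilyloxy)-2-[4-(triisopropylsilyloxy)phenyl]-2,3-dihydro-1-benzofuran-6-yl]boronic acid
Conditions: B2(OH)4 (3 equiv), Pd2(dba)3 (2.5 mol%), XPhos (10 mol%), KOAc (3 equiv), EtOH/THF, 80 °C
Reagents that add atoms: tetrahydroxydiboron, OB(O)B(O)O
Why: Miyaura-type borylation of the unhindered aryl triflate with the diboronic acid gives the free boronic acid directly; the weak base and the temperature do not touch the aryl silyl ethers or the two stereocentres.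

**Step 11**
Reactants: 17 4-acetoxystyrene
Product: 19 4-(triisopropylsilyloxy)styrene, via 4-vinylphenol 18 (not isolated)
Conditions: K2CO3 (0.2 equiv), MeOH, 0 °C; cold extractive work-up; TIPSCl, imidazole, DMF, 0 °C to rt
Reagents that add atoms: chlorotriisopropylsilane, CC(C)[Si](Cl)(C(C)C)C(C)C
Why: Base-catalysed methanolysis of the aryl acetate, then silylation of the crude phenol before it can polymerise.

**Step 12**
Reactants: 9 (2S)-4-(triisopropylsilyloxy)-2-[4-(triisopropylsilyloxy)phenyl]-6-(trifluoromethylsulfonyloxy)-2,3-dihydro-1-benzofuran-3-carboxylic acid; 19 4-(triisopropylsilyloxy)styrene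
Product: 20 (2S)-4-(triisopropylsilyloxy)-2-[4-(triisopropylsilyloxy)phenyl]-6-[(E)-2-[4-(triisopropylsilyloxy)phenyl]ethenyl]-2,3-dihydro-1-benzofuran-3-carboxylic acid (C3 epimers)
Conditions: Pd(OAc)2 (5 mol%), PPh3 (12 mol%), LiCl (3 equiv), Et3N (4 equiv), DMF, 90 °C
Reagents that add atoms: none
Why: Heck reaction of the aryl triflate: chloride turns the arylpalladium triflate into the neutral arylpalladium chloride, which adds to the terminal carbon of the styrene, and syn β-hydride elimination gives the E-stilbene. The acid travels as its ammonium salt, and the triflate is used up before any nickel step on this branch.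

**Step 13**
Reactants: 20 (2S)-4-(triisopropylsilyloxy)-2-[4-(triisopropylsilyloxy)phenyl]-6-[(E)-2-[4-(triisopropylsilyloxy)phenyl]ethenyl]-2,3-dihydro-1-benzofuran-3-carboxylic acid
Product: 21 4,5,6,7-tetrachloro-1,3-dioxoisoindolin-2-yl (2S)-4-(triisopropylsilyloxy)-2-[4-(triisopropylsilyloxy)phenyl]-6-[(E)-2-[4-(triisopropylsilyloxy)phenyl]ethenyl]-2,3-dihydro-1-benzofuran-3-carboxylate (C3 epimers)
Conditions: N-hydroxytetrachlorophthalimide, DIC, DMAP (10 mol%), CH2Cl2, rt
Reagents that add atoms: N-hydroxytetrachlorophthalimide, ON1C(=O)c2c(Cl)c(Cl)c(Cl)c(Cl)c2C1=O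
Why: Carbodiimide esterification to the tetrachlorinated redox-active ester, the more easily reduced ester class that couplings with boronic acids need.

**Step 14**
Reactants: 21 4,5,6,7-tetrachloro-1,3-dioxoisoindolin-2-yl (2S)-4-(triisopropylsilyloxy)-2-[4-(triisopropylsilyloxy)phenyl]-6-[(E)-2-[4-(triisopropylsilyloxy)phenyl]ethenyl]-2,3-dihydro-1-benzofuran-3-carboxylate; 16 [(2S,3S)-3-[3,5-bis(triisopropylsilyloxy)phenyl]-4-(triisopropylsilyloxy)-2-[4-(triisopropylsilyloxy)phenyl]-2,3-dihydro-1-benzofuran-6-yl]boronic acid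
Product: 22 heptakis(triisopropylsilyl) ether of 23 (all seven phenol oxygens silylated; 2S,3S,2'S,3'S; E)
Conditions: 16 (2 equiv), NiCl2·6H2O (20 mol%), bathophenanthroline (20 mol%), Et3N (10 equiv), 1,4-dioxane/DMF 10:1, 75 °C
Reagents that add atoms: none
Why: Nickel-catalysed decarboxylative Suzuki-type arylation of a secondary redox-active ester: the arylnickel species formed from 16 reduces 21, and the planar benzylic C3 radical left after loss of CO2 is captured by nickel anti to the C2 aryl group, so that reductive elimination forms C3–C6' with C3 as S, trans to C2. The centres of 16 take no part, and addition of the stabilised radical to the stilbene should be slower than its capture by nickel.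

**Step 15**
Reactants: 22 heptakis(triisopropylsilyl) ether of 23
Product: 23 (2S,3S)-3-[(2S,3S)-3-(3,5-dihydroxyphenyl)-4-hydroxy-2-(4-hydroxyphenyl)-2,3-dihydro-1-benzofuran-6-yl]-2-(4-hydroxyphenyl)-6-[(E)-2-(4-hydroxyphenyl)ethenyl]-2,3-dihydro-1-benzofuran-4-ol (the target)
Conditions: Bu4NF (10 equiv), AcOH (10 equiv), THF, 0 °C to rt, argon, dark
Reagents that add atoms: none
Why: Fluoride cleaves all seven aryl silyl ethers, and acetic acid keeps the phenols protonated so that neither air oxidation nor quinone-methide opening of the O1–C2 bonds sets in. No acid, Lewis acid or hydrogen is used, so the stilbene and both benzylic ethers should survive.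

## Compound list

1 | (S)-naringenin, (2S)-5,7-dihydroxy-2-(4-hydroxyphenyl)chroman-4-one | Oc1cc(O)c2c(c1)O[C@H](c1ccc(O)cc1)CC2=O | starting material
2 | (2S)-5-hydroxy-2-(4-hydroxyphenyl)-4-oxochroman-7-yl trifluoromethanesulfonate | FC(F)(F)S(=O)(=O)Oc1cc(O)c2c(c1)O[C@H](c1ccc(O)cc1)CC2=O | intermediate
3 | (2S)-5-hydroxy-4-oxo-2-[4-(triisopropylsilyloxy)phenyl]chroman-7-yl trifluoromethanesulfonate | FC(F)(F)S(=O)(=O)Oc1cc(O)c2c(c1)O[C@H](c1ccc(O[Si](C(C)C)(C(C)C)C(C)C)cc1)CC2=O | intermediate
4 | (2S)-5-hydroxy-4-oxo-3-(trifluoroacetyl)-2-[4-(triisopropylsilyloxy)phenyl]chroman-7-yl trifluoromethanesulfonate (C3 unassigned, largely enolised) | FC(F)(F)S(=O)(=O)Oc1cc(O)c2c(c1)O[C@H](c1ccc(O[Si](C(C)C)(C(C)C)C(C)C)cc1)C(C(=O)C(F)(F)F)C2=O | intermediate (not isolated)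
5 | (2R)-3-diazo-5-hydroxy-4-oxo-2-[4-(triisopropylsilyloxy)phenyl]chroman-7-yl trifluoromethanesulfonate (same spatial arrangement at C2 as 1) | FC(F)(F)S(=O)(=O)Oc1cc(O)c2c(c1)O[C@H](c1ccc(O[Si](C(C)C)(C(C)C)C(C)C)cc1)C(=[N+]=[N-])C2=O | intermediate
6 | (2R)-4-hydroxy-3-(oxomethylidene)-2-[4-(triisopropylsilyloxy)phenyl]-2,3-dihydro-1-benzofuran-6-yl trifluoromethanesulfonate (ketene; C2 arrangement as in 5) | FC(F)(F)S(=O)(=O)Oc1cc(O)c2c(c1)O[C@H](c1ccc(O[Si](C(C)C)(C(C)C)C(C)C)cc1)C2=C=O | intermediate (not isolated)
7 | methyl (2S)-4-hydroxy-2-[4-(triisopropylsilyloxy)phenyl]-6-(trifluoromethylsulfonyloxy)-2,3-dihydro-1-benzofuran-3-carboxylate (both C3 epimers) | FC(F)(F)S(=O)(=O)Oc1cc(O)c2c(c1)O[C@H](c1ccc(O[Si](C(C)C)(C(C)C)C(C)C)cc1)C2C(=O)OC | intermediate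
8 | methyl (2S)-4-(triisopropylsilyloxy)-2-[4-(triisopropylsilyloxy)phenyl]-6-(trifluoromethylsulfonyloxy)-2,3-dihydro-1-benzofuran-3-carboxylate (C3 epimers) | FC(F)(F)S(=O)(=O)Oc1cc(O[Si](C(C)C)(C(C)C)C(C)C)c2c(c1)O[C@H](c1ccc(O[Si](C(C)C)(C(C)C)C(C)C)cc1)C2C(=O)OC | intermediate
9 | (2S)-4-(triisopropylsilyloxy)-2-[4-(triisopropylsilyloxy)phenyl]-6-(trifluoromethylsulfonyloxy)-2,3-dihydro-1-benzofuran-3-carboxylic acid (C3 epimers) | FC(F)(F)S(=O)(=O)Oc1cc(O[Si](C(C)C)(C(C)C)C(C)C)c2c(c1)O[C@H](c1ccc(O[Si](C(C)C)(C(C)C)C(C)C)cc1)C2C(=O)O | intermediate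
10 | 1,3-dioxoisoindolin-2-yl (2S)-4-(triisopropylsilyloxy)-2-[4-(triisopropylsilyloxy)phenyl]-6-(trifluoromethylsulfonyloxy)-2,3-dihydro-1-benzofuran-3-carboxylate (C3 epimers) | FC(F)(F)S(=O)(=O)Oc1cc(O[Si](C(C)C)(C(C)C)C(C)C)c2c(c1)O[C@H](c1ccc(O[Si](C(C)C)(C(C)C)C(C)C)cc1)C2C(=O)ON1C(=O)c2ccccc2C1=O | intermediate
11 | 5-bromobenzene-1,3-diol | Oc1cc(O)cc(Br)c1 | starting material
12 | 1-bromo-3,5-bis(triisopropylsilyloxy)benzene | Brc1cc(O[Si](C(C)C)(C(C)C)C(C)C)cc(O[Si](C(C)C)(C(C)C)C(C)C)c1 | intermediate
13 | 3,5-bis(triisopropylsilyloxy)phenyllithium | [Li]c1cc(O[Si](C(C)C)(C(C)C)C(C)C)cc(O[Si](C(C)C)(C(C)C)C(C)C)c1 | intermediate (not isolated)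
14 | [3,5-bis(triisopropylsilyloxy)phenyl]zinc chloride | Cl[Zn]c1cc(O[Si](C(C)C)(C(C)C)C(C)C)cc(O[Si](C(C)C)(C(C)C)C(C)C)c1 | intermediate (not isolated)
15 | (2S,3S)-3-[3,5-bis(triisopropylsilyloxy)phenyl]-4-(triisopropylsilyloxy)-2-[4-(triisopropylsilyloxy)phenyl]-2,3-dihydro-1-benzofuran-6-yl trifluoromethanesulfonate | FC(F)(F)S(=O)(=O)Oc1cc(O[Si](C(C)C)(C(C)C)C(C)C)c2c(c1)O[C@H](c1ccc(O[Si](C(C)C)(C(C)C)C(C)C)cc1)[C@H]2c1cc(O[Si](C(C)C)(C(C)C)C(C)C)cc(O[Si](C(C)C)(C(C)C)C(C)C)c1 | intermediate
16 | [(2S,3S)-3-[3,5-bis(triisopropylsilyloxy)phenyl]-4-(triisopropylsilyloxy)-2-[4-(triisopropylsilyloxy)phenyl]-2,3-dihydro-1-benzofuran-6-yl]boronic acid | OB(O)c1cc(O[Si](C(C)C)(C(C)C)C(C)C)c2c(c1)O[C@H](c1ccc(O[Si](C(C)C)(C(C)C)C(C)C)cc1)[C@H]2c1cc(O[Si](C(C)C)(C(C)C)C(C)C)cc(O[Si](C(C)C)(C(C)C)C(C)C)c1 | intermediate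
17 | 4-acetoxystyrene | CC(=O)Oc1ccc(C=C)cc1 | starting material
18 | 4-vinylphenol | Oc1ccc(C=C)cc1 | intermediate (not isolated)
19 | 4-(triisopropylsilyloxy)styrene | C=Cc1ccc(O[Si](C(C)C)(C(C)C)C(C)C)cc1 | intermediate
20 | (2S)-4-(triisopropylsilyloxy)-2-[4-(triisopropylsilyloxy)phenyl]-6-[(E)-2-[4-(triisopropylsilyloxy)phenyl]ethenyl]-2,3-dihydro-1-benzofuran-3-carboxylic acid (C3 epimers) | CC(C)[Si](C(C)C)(C(C)C)Oc1ccc(/C=C/c2cc(O[Si](C(C)C)(C(C)C)C(C)C)c3c(c2)O[C@H](c2ccc(O[Si](C(C)C)(C(C)C)C(C)C)cc2)C3C(=O)O)cc1 | intermediate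
21 | 4,5,6,7-tetrachloro-1,3-dioxoisoindolin-2-yl ester of 20 (C3 epimers) | CC(C)[Si](C(C)C)(C(C)C)Oc1ccc(/C=C/c2cc(O[Si](C(C)C)(C(C)C)C(C)C)c3c(c2)O[C@H](c2ccc(O[Si](C(C)C)(C(C)C)C(C)C)cc2)C3C(=O)ON2C(=O)c3c(Cl)c(Cl)c(Cl)c(Cl)c3C2=O)cc1 | intermediate
22 | heptakis(triisopropylsilyl) ether of 23 (2S,3S,2'S,3'S; E) | CC(C)[Si](C(C)C)(C(C)C)Oc1ccc(/C=C/c2cc(O[Si](C(C)C)(C(C)C)C(C)C)c3c(c2)O[C@H](c2ccc(O[Si](C(C)C)(C(C)C)C(C)C)cc2)[C@H]3c2cc(O[Si](C(C)C)(C(C)C)C(C)C)c3c(c2)O[C@H](c2ccc(O[Si](C(C)C)(C(C)C)C(C)C)cc2)[C@H]3c2cc(O[Si](C(C)C)(C(C)C)C(C)C)cc(O[Si](C(C)C)(C(C)C)C(C)C)c2)cc1 | intermediate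
23 | (2S,3S)-3-[(2S,3S)-3-(3,5-dihydroxyphenyl)-4-hydroxy-2-(4-hydroxyphenyl)-2,3-dihydro-1-benzofuran-6-yl]-2-(4-hydroxyphenyl)-6-[(E)-2-(4-hydroxyphenyl)ethenyl]-2,3-dihydro-1-benzofuran-4-ol | Oc1ccc(/C=C/c2cc(O)c3c(c2)O[C@H](c2ccc(O)cc2)[C@H]3c2cc(O)c3c(c2)O[C@H](c2ccc(O)cc2)[C@H]3c2cc(O)cc(O)c2)cc1 | target

## Step count and least certain steps

Total: 15 steps. Longest linear sequence: 11 steps (steps 1–7, 9, 10, 14, 15).

**Step 4 (key step, proposed new method).**
- Risk: hydride migration from C2 to a carbene centre at C3 with aromatisation to the flavone, which erases C2. Also insertion of the carbene into the O–H bond of the solvent, slow conversion because the chelated ketone sheds its excitation by proton transfer, or light-induced cleavage of the benzylic O1–C2 bond.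
- Fallback (known chemistry, a different way to contract the ring): 3 is silylated at the chelated 5-hydroxyl (TIPSOTf, 2,6-lutidine, CH2Cl2) to give (2S)-4-oxo-5-(triisopropylsilyloxy)-2-[4-(triisopropylsilyloxy)phenyl]chroman-7-yl trifluoromethanesulfonate F1. F1 is then treated with PhI(OAc)2 and catalytic H2SO4 in HC(OMe)3 at rt. The methyl enol ether is attacked by the iodane at C3 anti to the C2 aryl group, the ring-A carbon shifts from C4 to C3 as iodobenzene leaves, and the dimethoxycarbenium ion collapses to the methyl ester. The product is 8 as its trans epimer, where the route is rejoined.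
- This fallback needs no enolate and no light and leaves out steps 3 to 5. Its own weak point is the competing shift of the C2 aryl group.

**Step 3.**
- Risk: expulsion of the ring-A phenoxide from the C3 carbanion (dianion or diketonate), which opens the pyranone to a chalcone that recloses without facial control and so erodes C2. Incomplete second deprotonation is the other risk.
- Fallback (acylation without a free enolate): 3 is treated with TMSOTf and Et3N in CH2Cl2 at 0 °C to give (2S)-4,5-bis(trimethylsilyloxy)-2-[4-(triisopropylsilyloxy)phenyl]-2H-chromen-7-yl trifluoromethanesulfonate F2, which is C-acylated at C3 with trifluoroacetic anhydride. Aqueous work-up removes the silyl groups and gives 4, which enters the same azide transfer, run cold.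
- If the diketonate stage is the leak, the fallback given for step 4 avoids the diazoketone altogether.

**Step 14.**
- Risk: slow capture of the hindered benzylic radical (flanked by the C2 aryl group and the C4 silyloxy group), leading to dimerisation or reduction. Also loss of the boronic acid by protodeboronation at 75 °C, and partial desilylation by the amine in wet DMF.
- Fallback (ring 2 as the arylzinc type that step 9 uses at rt): 15 is stannylated ((Bu3Sn)2, Pd(PPh3)4, LiCl, 1,4-dioxane, 100 °C) to tributyl[(2S,3S)-3-[3,5-bis(triisopropylsilyloxy)phenyl]-4-(triisopropylsilyloxy)-2-[4-(triisopropylsilyloxy)phenyl]-2,3-dihydro-1-benzofuran-6-yl]stannane F3. Tin–lithium exchange (n-BuLi, THF, −78 °C) gives the corresponding aryllithium F4, and ZnCl2 gives the arylzinc chloride F5. F5 (1.5 equiv) is coupled with 21 under NiCl2·dme and 4,4'-di-tert-butyl-2,2'-bipyridine in THF/DMF at rt to give 22.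

**Step 9.**
- Risk: insertion of low-valent nickel into the aryl triflate with biaryl formation, incomplete trans selectivity, or radical dimerisation.
- Fallback (remove the triflate before the radical step): 9 is borylated (B2pin2, PdCl2(dppf), KOAc, 1,4-dioxane, 85 °C) to (2S)-6-(4,4,5,5-tetramethyl-1,3,2-dioxaborolan-2-yl)-4-(triisopropylsilyloxy)-2-[4-(triisopropylsilyloxy)phenyl]-2,3-dihydro-1-benzofuran-3-carboxylic acid F6. F6 is esterified with N-hydroxyphthalimide and DIC to its 1,3-dioxoisoindolin-2-yl ester F7. F7 is arylated with 14 under the conditions of step 9 to the (2S,3S)-3-[3,5-bis(triisopropylsilyloxy)phenyl] pinacol boronate F8, whose pinacol group is removed with NaIO4 and NH4OAc in acetone/water to give 16.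

**Step 6.**
- Risk: loss of aryl silyl groups or sluggish hydrolysis of the hindered ester at 80 °C.
- Fallback (hydrolysis before silylation): 7 is saponified with LiOH in THF/water at 0 °C to (2S)-4-hydroxy-2-[4-(triisopropylsilyloxy)phenyl]-6-(trifluoromethylsulfonyloxy)-2,3-dihydro-1-benzofuran-3-carboxylic acid F9. Any 4'-silyl group lost here is put back in the next operation. Excess TIPSOTf and 2,6-lutidine give the triisopropylsilyl ester of 9, F10, which is not isolated. Brief treatment with K2CO3 in MeOH/water at 0 °C cleaves only the silyl ester and gives 9.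

## Further compounds

F1 | step 4 | (2S)-4-oxo-5-(triisopropylsilyloxy)-2-[4-(triisopropylsilyloxy)phenyl]chroman-7-yl trifluoromethanesulfonate | FC(F)(F)S(=O)(=O)Oc1cc(O[Si](C(C)C)(C(C)C)C(C)C)c2c(c1)O[C@H](c1ccc(O[Si](C(C)C)(C(C)C)C(C)C)cc1)CC2=O
F2 | step 3 | (2S)-4,5-bis(trimethylsilyloxy)-2-[4-(triisopropylsilyloxy)phenyl]-2H-chromen-7-yl trifluoromethanesulfonate | FC(F)(F)S(=O)(=O)Oc1cc(O[Si](C)(C)C)c2c(c1)O[C@H](c1ccc(O[Si](C(C)C)(C(C)C)C(C)C)cc1)C=C2O[Si](C)(C)C
F3 | step 14 | tributyl[(2S,3S)-3-[3,5-bis(triisopropylsilyloxy)phenyl]-4-(triisopropylsilyloxy)-2-[4-(triisopropylsilyloxy)phenyl]-2,3-dihydro-1-benzofuran-6-yl]stannane | CCCC[Sn](CCCC)(CCCC)c1cc(O[Si](C(C)C)(C(C)C)C(C)C)c2c(c1)O[C@H](c1ccc(O[Si](C(C)C)(C(C)C)C(C)C)cc1)[C@H]2c1cc(O[Si](C(C)C)(C(C)C)C(C)C)cc(O[Si](C(C)C)(C(C)C)C(C)C)c1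
F4 | step 14 | [(2S,3S)-3-[3,5-bis(triisopropylsilyloxy)phenyl]-4-(triisopropylsilyloxy)-2-[4-(triisopropylsilyloxy)phenyl]-2,3-dihydro-1-benzofuran-6-yl]lithium | [Li]c1cc(O[Si](C(C)C)(C(C)C)C(C)C)c2c(c1)O[C@H](c1ccc(O[Si](C(C)C)(C(C)C)C(C)C)cc1)[C@H]2c1cc(O[Si](C(C)C)(C(C)C)C(C)C)cc(O[Si](C(C)C)(C(C)C)C(C)C)c1
F5 | step 14 | [(2S,3S)-3-[3,5-bis(triisopropylsilyloxy)phenyl]-4-(triisopropylsilyloxy)-2-[4-(triisopropylsilyloxy)phenyl]-2,3-dihydro-1-benzofuran-6-yl]zinc chloride | Cl[Zn]c1cc(O[Si](C(C)C)(C(C)C)C(C)C)c2c(c1)O[C@H](c1ccc(O[Si](C(C)C)(C(C)C)C(C)C)cc1)[C@H]2c1cc(O[Si](C(C)C)(C(C)C)C(C)C)cc(O[Si](C(C)C)(C(C)C)C(C)C)c1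
F6 | step 9 | (2S)-6-(4,4,5,5-tetramethyl-1,3,2-dioxaborolan-2-yl)-4-(triisopropylsilyloxy)-2-[4-(triisopropylsilyloxy)phenyl]-2,3-dihydro-1-benzofuran-3-carboxylic acid (C3 epimers) | CC1(C)OB(OC1(C)C)c1cc(O[Si](C(C)C)(C(C)C)C(C)C)c2c(c1)O[C@H](c1ccc(O[Si](C(C)C)(C(C)C)C(C)C)cc1)C2C(=O)O
F7 | step 9 | 1,3-dioxoisoindolin-2-yl ester of F6 (C3 epimers) | CC1(C)OB(OC1(C)C)c1cc(O[Si](C(C)C)(C(C)C)C(C)C)c2c(c1)O[C@H](c1ccc(O[Si](C(C)C)(C(C)C)C(C)C)cc1)C2C(=O)ON1C(=O)c2ccccc2C1=O
F8 | step 9 | 2-[(2S,3S)-3-[3,5-bis(triisopropylsilyloxy)phenyl]-4-(triisopropylsilyloxy)-2-[4-(triisopropylsilyloxy)phenyl]-2,3-dihydro-1-benzofuran-6-yl]-4,4,5,5-tetramethyl-1,3,2-dioxaborolane | CC1(C)OB(OC1(C)C)c1cc(O[Si](C(C)C)(C(C)C)C(C)C)c2c(c1)O[C@H](c1ccc(O[Si](C(C)C)(C(C)C)C(C)C)cc1)[C@H]2c1cc(O[Si](C(C)C)(C(C)C)C(C)C)cc(O[Si](C(C)C)(C(C)C)C(C)C)c1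
F9 | step 6 | (2S)-4-hydroxy-2-[4-(triisopropylsilyloxy)phenyl]-6-(trifluoromethylsulfonyloxy)-2,3-dihydro-1-benzofuran-3-carboxylic acid (C3 epimers) | FC(F)(F)S(=O)(=O)Oc1cc(O)c2c(c1)O[C@H](c1ccc(O[Si](C(C)C)(C(C)C)C(C)C)cc1)C2C(=O)O
F10 | step 6 | triisopropylsilyl (2S)-4-(triisopropylsilyloxy)-2-[4-(triisopropylsilyloxy)phenyl]-6-(trifluoromethylsulfonyloxy)-2,3-dihydro-1-benzofuran-3-carboxylate (C3 epimers) | FC(F)(F)S(=O)(=O)Oc1cc(O[Si](C(C)C)(C(C)C)C(C)C)c2c(c1)O[C@H](c1ccc(O[Si](C(C)C)(C(C)C)C(C)C)cc1)C2C(=O)O[Si](C(C)C)(C(C)C)C(C)C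
A1 | alternative 1 | anti-1,2-diaryl secondary pinacol boronate: C2 bears the boronate and 4-methoxyphenyl; C3 bears 2,6-bis(methoxymethoxy)-4-[(tert-butyldimethylsilyloxy)methyl]phenyl and the (2S,3S)-3-(3,5-dimethoxyphenyl)-4-methoxy-2-(4-methoxyphenyl)-2,3-dihydro-1-benzofuran-6-yl group | CC1(C)OB(OC1(C)C)[C@@H](c1ccc(OC)cc1)[C@H](c1c(OCOC)cc(CO[Si](C)(C)C(C)(C)C)cc1OCOC)c1cc(OC)c2c(c1)O[C@H](c1ccc(OC)cc1)[C@H]2c1cc(OC)cc(OC)c1
A2 | alternative 2 | 5-[(2S,3S)-6-bromo-4-methoxy-2-(4-methoxyphenyl)-2,3-dihydro-1-benzofuran-3-yl]-2-[1-(3,5-dimethoxyphenyl)-2-methoxy-2-(4-methoxyphenyl)ethyl]-3-(triisopropylsilyloxy)phenol (chain methine configured as in the SMILES, methoxy carbon unassigned) | Brc1cc(OC)c2c(c1)O[C@H](c1ccc(OC)cc1)[C@H]2c1cc(O)c([C@H](c2cc(OC)cc(OC)c2)C(OC)c2ccc(OC)cc2)c(O[Si](C(C)C)(C(C)C)C(C)C)c1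
A3 | alternative 3 | methyl (2S,3S)-3-[(2S,3S)-3-(3,5-dimethoxyphenyl)-4-hydroxy-2-(4-methoxyphenyl)-2,3-dihydro-1-benzofuran-6-yl]-4-hydroxy-2-(4-methoxyphenyl)-2,3-dihydro-1-benzofuran-6-carboxylate | COC(=O)c1cc(O)c2c(c1)O[C@H](c1ccc(OC)cc1)[C@H]2c1cc(O)c2c(c1)O[C@H](c1ccc(OC)cc1)[C@H]2c1cc(OC)cc(OC)c1
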